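(All constants are invented.)

Answer 4 questions about a flask in which solid substrate has to dissolve before the catalyst can reach it.

    starting material + free catalyst ⇌ catalyst intermediate A (K1 = 1700 M⁻¹, k1 = 56 M⁻¹ s⁻¹)
    catalyst intermediate A ⇌ catalyst intermediate B (K2 = 0.37, k2 = 9.1 s⁻¹)
    reagent + catalyst intermediate B → catalyst intermediate C (k3 = 1100 M⁻¹ s⁻¹)
    catalyst intermediate C → free catalyst + target (k4 = 35 s⁻¹)
    solid substrate ⇌ starting material, rate k5*(cs5 - [starting material]) while solid is left; crystals form when [starting material] > cs5 (cs5 = 6.0 mM, k5 = 0.016 s⁻¹)

solid substrate 10 mM; reagent 10.0 mM; free catalyst 100 µM; time 2.5 min

- why nothing more happens at 2.5 min, or that something still does (for what has run out or reacted, a solid counts together with what of it has only dissolved) (all of the solid substrate has reacted / it is still moving / the reagent has run out first / no working catalyst is left / forward and back rates have come level)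
- part of the solid substrate that has turned into other species by 2.5 min (what has only dissolved does not count)
- amount of target at 2.5 min, in percent of the solid substrate charged
- amount of starting material at 2.5 min, in percent of the solid substrate charged

- solid substrate is a solid; its amount is given per volume of the solution
- at the start none of the solid substrate is in solution
- what has only dissolved of solid substrate counts as not reacted
- the reaction counts as stopped when no species that holds the solid substrate changes by six tenths of a point or more over the second half of the time
- starting material means what is dissolved; the solid is not counted in it
- run time (flask): 2.5 min

Follow one molecule of starting material, taking the charges as they stand. Free catalyst catches it at 0.00560 s⁻¹. On catalyst intermediate B it meets a fork: reagent carries it on at 11.0 s⁻¹, or it falls back to catalyst intermediate A at 24.6 s⁻¹, so it goes on with chance 30.9 %. Catalyst intermediate A therefore moves forward at 2.81 s⁻¹, and it releases the molecule far more slowly, at 0.0329 s⁻¹, so a caught molecule gets through with chance 98.8 %.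

Call 0.00554 s⁻¹ the capture constant, the catch rate times the chance of getting through. Seen from the catalyst, catching is the rate-limiting step: even with c(starting material) at its solubility, a free catalyst is caught at 0.336 s⁻¹, slower than both the forward move and the release of target.

Now treat c(starting material) as a first-order lag: dissolving fills it, capture drains it. It climbs with time constant 46.4 s toward 4.46 mM, which puts it at 42.8 % of the charge at 2.5 min. Integrating the drain gives target 26.0 %, and I take conversion as equal, since the catalyst charge is far smaller than the solid charge. Dissolved in total is 6.88 mM, less than the 10 mM charged, so solid remains and the flask is still moving.

The forecast gives it is still moving, conversion 23.5 %, target 23 % and starting material 44 %, holding that “Catalyst binding of dissolved substrate is the slow step”. My target stands higher.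

The flask gives it is still moving, conversion 23.9 %, target 23.7 % and starting material 43.9 %.

In this flask free catalyst stands at 87.7 % of its charge at 2.50 min, and scaled by that share the capture constant reads 0.00486 s⁻¹. Now take the neighbour with 0.25 mM of free catalyst, other charges and the time held. Its capture constant is 0.0138 s⁻¹, its time constant 33.5 s, its plateau 3.22 mM, and the same lag gives target 51.9 %. That neighbour gives target 48.4 %.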